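In benzofuran numbering (ring A benzo, ring B dihydrofuran) the target is cut across ring B at C2–C3 and O1–C2, which removes C2 and its aryl group as a one-carbon benzylidene unit. The cut exploits the fact that C3, a diarylmethine, sits on C3a of ring A between the oxygen-bearing carbons C4 and C7a, so O=C7a–C3a=C3 can be unmasked as an ortho-quinone methide of a symmetric resorcinol. One operation, a [4+1] annulation with a chiral sulfonium benzylide, forms both bonds, ring B and both stereocentres. Its precursors are a symmetric 2-[aryl(tosyl)methyl]resorcinol ester and a twofold-symmetric 2,5-dimethylthiolanium salt; ester adjustment and debenzylation follow.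

Key step: step 7

Remark on the chemistry: the sulfide is chosen by analogy with the known asymmetric benzylidene transfer by trans-2,5-dimethylthiolane to aldehydes, where the handedness of the sulfide decides whether (S,S)-stilbene oxide or its enantiomer forms; here the (2S,5S)-sulfide is used for 2S, and the mirror-image salt from (2S,5S)-hexane-2,5-diol would be taken if experiment showed the opposite sense.

Step 1
Reactants: 1 (2R,5R)-hexane-2,5-diol
Product: 2 (2R,5R)-hexane-2,5-diyl dimethanesulfonate
Conditions: MsCl (2.5 equiv), Et3N (3 equiv), CH2Cl2, −20 → 0 °C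
Reagents that add atoms: methanesulfonyl chloride, CS(=O)(=O)Cl
Why: Mesylation takes place at the two hydroxyl oxygens only, so both stereocentres are carried over unchanged into a bis-electrophile.

Step 2
Reactants: 2 (2R,5R)-hexane-2,5-diyl dimethanesulfonate
Product: 3 (2S,5S)-2,5-dimethylthiolane
Conditions: Na2S·9H2O (1.2 equiv), EtOH, rt; distillation
Reagents that add atoms: sodium sulfide (used as the nonahydrate), [Na+].[Na+].[S-2]
Why: Two consecutive SN2 displacements by sulfur, the second a 5-exo-tet ring closure, invert both centres and give the twofold-symmetric trans-thiolane, which is the established access to this sulfide class.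

Step 3
Reactants: 3 (2S,5S)-2,5-dimethylthiolane, 4 4-(benzyloxy)benzyl bromide
Product: 5 (2S,5S)-1-{[4-(benzyloxy)phenyl]methyl}-2,5-dimethylthiolan-1-ium tetrafluoroborate
Conditions: NaBF4 (2 equiv), acetone, rt, dark; filtration, trituration with Et2O
Reagents that add atoms: sodium tetrafluoroborate, [Na+].F[B-](F)(F)F
Why: S-alkylation of the sulfide by the activated benzylic bromide with anion metathesis (NaBr precipitates) should give a salt whose non-nucleophilic counter-ion cannot reverse the alkylation of this electron-rich benzyl group, and the twofold axis of the sulfide makes its two lone pairs equivalent so that a single sulfonium stereoisomer forms.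

Step 4
Reactants: 6 methyl 4-bromo-3,5-dihydroxybenzoate
Product: 7 methyl 4-bromo-3,5-bis(methoxymethoxy)benzoate
Conditions: MOMCl (3 equiv), iPr2NEt (4 equiv), CH2Cl2, 0 °C → rt
Reagents that add atoms: chloromethyl methyl ether, COCCl
Why: O-alkylation of both phenols (acetal protection) removes the acidic protons before metalation and installs groups that chelate the arylmetal and later leave under acid.

Step 5
Reactants: 7 methyl 4-bromo-3,5-bis(methoxymethoxy)benzoate, 8 3,5-bis(benzyloxy)benzaldehyde
Product: 10 methyl 4-{[3,5-bis(benzyloxy)phenyl](hydroxy)methyl}-3,5-bis(methoxymethoxy)benzoate (racemic), via arylmagnesium chloride 9 (not isolated)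
Conditions: iPrMgCl·LiCl (1.15 equiv), THF, −15 °C; then 8 (1.2 equiv), −15 °C → rt; aq. NH4Cl
Reagents that add atoms: none
Why: Bromine–magnesium exchange with the turbo-Grignard reagent is favoured by the two flanking chelating acetal oxygens and the para ester and tolerates the ester at low temperature, and 1,2-addition of the arylmagnesium to the aldehyde gives the diarylmethanol, whose racemic centre is erased later.

Step 6
Reactants: 10 methyl 4-{[3,5-bis(benzyloxy)phenyl](hydroxy)methyl}-3,5-bis(methoxymethoxy)benzoate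
Product: 12 methyl 4-{[3,5-bis(benzyloxy)phenyl](4-methylbenzenesulfonyl)methyl}-3,5-dihydroxybenzoate (racemic), via bis-MOM sulfone 11 (not isolated)
Conditions: TolSO2Na (5 equiv), 6 M aq. HCl, THF/MeOH, rt; then 45 °C
Reagents that add atoms: sodium 4-methylbenzenesulfinate, Cc1ccc(S(=O)[O-])cc1.[Na+]
Why: Acid ionises the doubly ortho-oxygenated benzhydrol and sulfinic acid captures the cation at sulfur (SN1 sulfonylation, the standard route to 2-(tosylalkyl)phenols), after which acid methanolysis cleaves both MOM acetals while the benzyl ethers and the methyl ester stay intact.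

Step 7
Reactants: 12 methyl 4-{[3,5-bis(benzyloxy)phenyl](4-methylbenzenesulfonyl)methyl}-3,5-dihydroxybenzoate, 5 (2S,5S)-1-{[4-(benzyloxy)phenyl]methyl}-2,5-dimethylthiolan-1-ium tetrafluoroborate
Product: 16 methyl (2S,3S)-2-[4-(benzyloxy)phenyl]-3-[3,5-bis(benzyloxy)phenyl]-4-hydroxy-2,3-dihydro-1-benzofuran-6-carboxylate, via ortho-quinone methide 13 (not isolated), via sulfonium benzylide 14 (not isolated), via betaine 15 (not isolated)
Conditions: 5 (1.5 equiv), Cs2CO3 (4 equiv), CH2Cl2/MeCN (4:1), 0 °C → rt
Reagents that add atoms: none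
Why: Cs2CO3 deprotonates one of the two equivalent phenols of 12 and p-toluenesulfinate is expelled (E1cB), which erases the sulfonyl-bearing centre and gives ortho-quinone methide 13, while the same base converts 5 into benzylide 14; the ylide carbon adds to the exocyclic methide carbon (future C3) in an aromatisation-driven conjugate addition to give betaine 15, whose phenoxide then displaces the thiolane at the benzylic carbon (future C2). The closest known reaction type is the formal [4+1] annulation of ortho-quinone methides released from 2-(tosylalkyl)phenols with sulfonium ylides, combined here with chiral-sulfide benzylidene transfer of the Corey–Chaykovsky type. Ring B closes by a 5-exo-tet SN2 O-alkylation with inversion at C2. C2 is controlled by the (2S,5S)-thiolane, since only one sulfonium stereoisomer exists, the ylide should keep its aryl group turned away from the ring and the methide should approach the face remote from the neighbouring cis methyl group, which after inversion should give 2S; C3 follows from the preferred anti betaine with the two aryl groups apart, which closes to the trans ring and hence 3S. The step needs carbon attack at C3 to outrun proton transfer and O-benzylation, which the para ester should secure by raising the electrophilicity of 13, and it needs closure to outrun ionisation of the betaine, which the intramolecular phenoxide should ensure; the second hydroxyl takes no part and becomes the C4–OH.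

Step 8
Reactants: 16 methyl (2S,3S)-2-[4-(benzyloxy)phenyl]-3-[3,5-bis(benzyloxy)phenyl]-4-hydroxy-2,3-dihydro-1-benzofuran-6-carboxylate
Product: 17 (2S,3S)-2-[4-(benzyloxy)phenyl]-3-[3,5-bis(benzyloxy)phenyl]-6-(hydroxymethyl)-2,3-dihydro-1-benzofuran-4-ol
Conditions: iBu2AlH (4 equiv), CH2Cl2, −78 → 0 °C; aq. potassium sodium tartrate (KNaC4H4O6)
Reagents that add atoms: none
Why: Hydride reduction of the methyl ester to the primary benzylic alcohol proceeds with the phenol merely deprotonated, and neither stereocentre carries an acidifying group, so both should persist.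

Step 9
Reactants: 17 (2S,3S)-2-[4-(benzyloxy)phenyl]-3-[3,5-bis(benzyloxy)phenyl]-6-(hydroxymethyl)-2,3-dihydro-1-benzofuran-4-ol
Product: 18 (2S,3S)-2-[4-(benzyloxy)phenyl]-3-[3,5-bis(benzyloxy)phenyl]-4-hydroxy-2,3-dihydro-1-benzofuran-6-carbaldehyde
Conditions: MnO2 (activated, 15 equiv), CH2Cl2, rt
Reagents that add atoms: none
Why: Heterogeneous MnO2 oxidation is selective for the benzylic alcohol and stops at the aldehyde, leaving the phenol, the benzyl ethers and the dihydrofuran untouched.

Step 10
Reactants: 18 (2S,3S)-2-[4-(benzyloxy)phenyl]-3-[3,5-bis(benzyloxy)phenyl]-4-hydroxy-2,3-dihydro-1-benzofuran-6-carbaldehyde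
Product: 19 (2S,3S)-3-(3,5-dihydroxyphenyl)-4-hydroxy-2-(4-hydroxyphenyl)-2,3-dihydro-1-benzofuran-6-carbaldehyde
Conditions: BCl3 (1 M in CH2Cl2, 8 equiv), C6HMe5 (10 equiv), CH2Cl2, −78 °C; MeOH quench
Reagents that add atoms: none
Why: Lewis-acid cleavage of the three aryl benzyl ethers with pentamethylbenzene as a non-basic benzyl-cation scavenger prevents C-benzylation of the electron-rich rings and, at low temperature, should spare the aldehyde and the trans-dihydrofuran, whose C3 centre is not labile.

Compound list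
1 | (2R,5R)-hexane-2,5-diol | C[C@@H](O)CC[C@@H](C)O | starting material
2 | (2R,5R)-hexane-2,5-diyl dimethanesulfonate | C[C@@H](OS(C)(=O)=O)CC[C@@H](C)OS(C)(=O)=O | intermediate
3 | (2S,5S)-2,5-dimethylthiolane | C[C@H]1CC[C@H](C)S1 | intermediate
4 | 4-(benzyloxy)benzyl bromide | BrCc1ccc(OCc2ccccc2)cc1 | starting material
5 | (2S,5S)-1-{[4-(benzyloxy)phenyl]methyl}-2,5-dimethylthiolan-1-ium tetrafluoroborate | C[C@H]1CC[C@H](C)[S+]1Cc1ccc(OCc2ccccc2)cc1.F[B-](F)(F)F | intermediate
6 | methyl 4-bromo-3,5-dihydroxybenzoate | COC(=O)c1cc(O)c(Br)c(O)c1 | starting material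
7 | methyl 4-bromo-3,5-bis(methoxymethoxy)benzoate | COCOc1cc(C(=O)OC)cc(OCOC)c1Br | intermediate
8 | 3,5-bis(benzyloxy)benzaldehyde | O=Cc1cc(OCc2ccccc2)cc(OCc2ccccc2)c1 | starting material
9 | [4-(methoxycarbonyl)-2,6-bis(methoxymethoxy)phenyl]magnesium chloride, LiCl complex | COCOc1cc(C(=O)OC)cc(OCOC)c1[Mg]Cl.[Li+].[Cl-] | intermediate (not isolated)
10 | methyl 4-{[3,5-bis(benzyloxy)phenyl](hydroxy)methyl}-3,5-bis(methoxymethoxy)benzoate (racemic) | COCOc1cc(C(=O)OC)cc(OCOC)c1C(O)c1cc(OCc2ccccc2)cc(OCc2ccccc2)c1 | intermediate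
11 | methyl 4-{[3,5-bis(benzyloxy)phenyl](4-methylbenzenesulfonyl)methyl}-3,5-bis(methoxymethoxy)benzoate (racemic) | COCOc1cc(C(=O)OC)cc(OCOC)c1C(c1cc(OCc2ccccc2)cc(OCc2ccccc2)c1)S(=O)(=O)c1ccc(C)cc1 | intermediate (not isolated)
12 | methyl 4-{[3,5-bis(benzyloxy)phenyl](4-methylbenzenesulfonyl)methyl}-3,5-dihydroxybenzoate (racemic) | COC(=O)c1cc(O)c(C(c2cc(OCc3ccccc3)cc(OCc3ccccc3)c2)S(=O)(=O)c2ccc(C)cc2)c(O)c1 | intermediate
13 | methyl 4-{[3,5-bis(benzyloxy)phenyl]methylidene}-5-hydroxy-3-oxocyclohexa-1,5-diene-1-carboxylate (alkene geometry immaterial) | COC(=O)C1=CC(=O)C(=Cc2cc(OCc3ccccc3)cc(OCc3ccccc3)c2)C(O)=C1 | intermediate (not isolated)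
14 | (2S,5S)-1-{[4-(benzyloxy)phenyl]methanidyl}-2,5-dimethylthiolan-1-ium (sulfonium benzylide) | [CH-](c1ccc(OCc2ccccc2)cc1)[S+]1[C@@H](C)CC[C@@H]1C | intermediate (not isolated)
15 | (2S,5S)-1-{(1R,2S)-1-[4-(benzyloxy)phenyl]-2-[3,5-bis(benzyloxy)phenyl]-2-[2-hydroxy-4-(methoxycarbonyl)-6-oxidophenyl]ethyl}-2,5-dimethylthiolan-1-ium (anti betaine, zwitterion) | COC(=O)c1cc(O)c(c([O-])c1)[C@H](c1cc(OCc2ccccc2)cc(OCc2ccccc2)c1)[C@H](c1ccc(OCc2ccccc2)cc1)[S+]1[C@@H](C)CC[C@@H]1C | intermediate (not isolated)
16 | methyl (2S,3S)-2-[4-(benzyloxy)phenyl]-3-[3,5-bis(benzyloxy)phenyl]-4-hydroxy-2,3-dihydro-1-benzofuran-6-carboxylate | COC(=O)c1cc(O)c2c(c1)O[C@H](c1ccc(OCc3ccccc3)cc1)[C@H]2c1cc(OCc2ccccc2)cc(OCc2ccccc2)c1 | intermediate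
17 | (2S,3S)-2-[4-(benzyloxy)phenyl]-3-[3,5-bis(benzyloxy)phenyl]-6-(hydroxymethyl)-2,3-dihydro-1-benzofuran-4-ol | OCc1cc(O)c2c(c1)O[C@H](c1ccc(OCc3ccccc3)cc1)[C@H]2c1cc(OCc2ccccc2)cc(OCc2ccccc2)c1 | intermediate
18 | (2S,3S)-2-[4-(benzyloxy)phenyl]-3-[3,5-bis(benzyloxy)phenyl]-4-hydroxy-2,3-dihydro-1-benzofuran-6-carbaldehyde | O=Cc1cc(O)c2c(c1)O[C@H](c1ccc(OCc3ccccc3)cc1)[C@H]2c1cc(OCc2ccccc2)cc(OCc2ccccc2)c1 | intermediate
19 | (2S,3S)-3-(3,5-dihydroxyphenyl)-4-hydroxy-2-(4-hydroxyphenyl)-2,3-dihydro-1-benzofuran-6-carbaldehyde | O=Cc1cc(O)c2c(c1)O[C@H](c1ccc(O)cc1)[C@H]2c1cc(O)cc(O)c1 | target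

Total step count: 10. Longest linear sequence: 7 steps (6 to 19 through steps 4–10; the sulfonium branch from 1 through steps 1–3 and 7–10 is equally long).

Steps most likely to fail

Step 7. Facial discrimination at the ylide carbon or at the methide may be incomplete, the betaine may ionise at the electron-rich benzylic carbon before it closes, and the acidic spectator phenol may quench the ylide by proton transfer so that conversion stalls. The fallback gives up reagent control in favour of resolution and sets out from 12 and 4. Bromide 4 is alkylated onto inexpensive thiolane with NaBF4 in acetone to give 1-{[4-(benzyloxy)phenyl]methyl}thiolan-1-ium tetrafluoroborate F1, which can be used in large excess with Cs2CO3 to drive the annulation of 12 to the racemic trans ester, methyl (2RS,3RS)-2-[4-(benzyloxy)phenyl]-3-[3,5-bis(benzyloxy)phenyl]-4-hydroxy-2,3-dihydro-1-benzofuran-6-carboxylate F2. Its enantiomers are separated by preparative chromatography on an amylose-type chiral stationary phase, and the (2S,3S) enantiomer rejoins the route as 16.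

Step 6. The benzhydryl cation may alkylate the electron-rich bis(benzyloxy)phenyl ring of a second molecule, and the sulfinic acid may disproportionate during the slower acetal cleavage so that the sulfone reverts by solvolysis. The fallback forms the carbon–sulfur bond at the sulfide oxidation level and sets out from 10. Treatment with 4-methylbenzenethiol (3 equiv) and HCl in THF/MeOH, rt then 45 °C, should trap the cation with an acid-stable and stronger nucleophile. This gives in the flask methyl 4-{[3,5-bis(benzyloxy)phenyl][(4-methylphenyl)sulfanyl]methyl}-3,5-bis(methoxymethoxy)benzoate F3 and, after loss of the acetals, methyl 4-{[3,5-bis(benzyloxy)phenyl][(4-methylphenyl)sulfanyl]methyl}-3,5-dihydroxybenzoate F4. Oxidation of the sulfide with mCPBA (2.2 equiv, CH2Cl2, 0 °C) returns to the route at 12.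

Step 5. Bromine–magnesium exchange on the doubly ortho-substituted ring may be slow enough that addition of iPrMgCl or of 9 to the methyl ester competes. The fallback masks the carboxyl group as its lithium salt and sets out from 7. Saponification (LiOH, THF/H2O) gives 4-bromo-3,5-bis(methoxymethoxy)benzoic acid F5. nBuLi (2.1 equiv, THF, −78 °C) deprotonates the acid and then exchanges bromine for lithium to give lithium 4-lithio-3,5-bis(methoxymethoxy)benzoate F6, whose carboxylate is inert to the aryllithium. Addition of 8 gives 4-{[3,5-bis(benzyloxy)phenyl](hydroxy)methyl}-3,5-bis(methoxymethoxy)benzoic acid F7, and MeI with K2CO3 in DMF re-forms the methyl ester and returns to the route at 10.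

Further compounds
F1 | step 7 | 1-{[4-(benzyloxy)phenyl]methyl}thiolan-1-ium tetrafluoroborate | c1ccc(COc2ccc(C[S+]3CCCC3)cc2)cc1.F[B-](F)(F)F
F2 | step 7 | methyl (2RS,3RS)-2-[4-(benzyloxy)phenyl]-3-[3,5-bis(benzyloxy)phenyl]-4-hydroxy-2,3-dihydro-1-benzofuran-6-carboxylate (racemic trans) | COC(=O)c1cc(O)c2c(c1)O[C@H](c1ccc(OCc3ccccc3)cc1)[C@H]2c1cc(OCc2ccccc2)cc(OCc2ccccc2)c1.COC(=O)c1cc(O)c2c(c1)O[C@@H](c1ccc(OCc3ccccc3)cc1)[C@@H]2c1cc(OCc2ccccc2)cc(OCc2ccccc2)c1
F3 | step 6 | methyl 4-{[3,5-bis(benzyloxy)phenyl][(4-methylphenyl)sulfanyl]methyl}-3,5-bis(methoxymethoxy)benzoate (racemic) | COCOc1cc(C(=O)OC)cc(OCOC)c1C(Sc1ccc(C)cc1)c1cc(OCc2ccccc2)cc(OCc2ccccc2)c1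
F4 | step 6 | methyl 4-{[3,5-bis(benzyloxy)phenyl][(4-methylphenyl)sulfanyl]methyl}-3,5-dihydroxybenzoate (racemic) | COC(=O)c1cc(O)c(C(Sc2ccc(C)cc2)c2cc(OCc3ccccc3)cc(OCc3ccccc3)c2)c(O)c1
F5 | step 5 | 4-bromo-3,5-bis(methoxymethoxy)benzoic acid | COCOc1cc(C(=O)O)cc(OCOC)c1Br
F6 | step 5 | lithium 4-lithio-3,5-bis(methoxymethoxy)benzoate | [Li]c1c(OCOC)cc(C(=O)[O-])cc1OCOC.[Li+]
F7 | step 5 | 4-{[3,5-bis(benzyloxy)phenyl](hydroxy)methyl}-3,5-bis(methoxymethoxy)benzoic acid (racemic) | COCOc1cc(C(=O)O)cc(OCOC)c1C(O)c1cc(OCc2ccccc2)cc(OCc2ccccc2)c1
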